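**Plan**

- Numbering is that of pterocarpan: ring A is the trioxygenated benzene, ring B the pyran (O5, C6, C6a, C11a, C11b, C4a), ring C the furan (O11, C11a, C6a, C6b, C10a), ring D the methoxybenzene, ring E the dimethylpyran fused at C1–C2.
- Retrosynthesis: cut O5–C6 (ring B, last ring), then C6a–C11a (ring C, carbene C–H insertion), then the benzyl ether bond O11–C11a, then ring E (propargyl ether Claisen), back to 2,4,6-trihydroxybenzaldehyde, whose formyl carbon is C11a.
- Forward: ring A is bought; ring E is annulated at the oxygen next to the formyl group; ring D is attached through O11; ring C is closed by asymmetric C–H insertion; ring B is closed last by dehydrative etherification of the unprotected triol.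
- Stereochemistry: C6a and C11a are set together (cis, 6aS,11aS) by one catalyst-controlled dirhodium carbene C–H insertion and are only carried afterwards.
- Enabling feature: on ring C the hydroxymethyl carbon C6 (on C6a) and ring A (on C11a) are cis, so O5, the ring A oxygen ortho to C11b, lies within reach of C6, while O3 (para to C11b) cannot reach it. Ring B can therefore close on the free diphenol, and only as the cis-fused 6/5 system.

Key step: step 11

Assumption: Rh2(R-PTTL)4, dirhodium tetrakis[N-phthaloyl-(R)-tert-leucinate], is taken to select the enantiotopic benzylic C–H bond that leads to (2S,3R)-14; should the sense be opposite, the catalyst made from (S)-tert-leucine is used and nothing else changes.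

**Route**

Step 1
Reactants: 1 phloroglucinaldehyde (2,4,6-trihydroxybenzaldehyde)
Product: 2 bis-silyl ether (2-hydroxy-4,6-bis(triisopropylsilyloxy)benzaldehyde)
Conditions: TIPSCl (2.1 equiv), imidazole, DMF, 0 °C to rt
Reagents that add atoms: triisopropylsilyl chloride, CC(C)[Si](Cl)(C(C)C)C(C)C
Why: Silyl ether formation: the 4-hydroxyl and one of the two equivalent ortho hydroxyls should be silylated, whereas the last ortho hydroxyl, now locked in a hydrogen bond to the formyl oxygen, should resist a third silylation with the bulky chloride.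

Step 2
Reactants: 2 bis-silyl ether; 3 3-chloro-3-methylbut-1-yne
Product: 4 aryl propargyl ether (2-[(2-methylbut-3-yn-2-yl)oxy]-4,6-bis(triisopropylsilyloxy)benzaldehyde)
Conditions: DBU, CuCl2 (1 mol %), MeCN, 0 °C to rt
Reagents that add atoms: none
Why: Copper-catalysed propargylic substitution (O-alkylation of the phenoxide by the copper acetylide/allenylidene of 3) should ether the only free hydroxyl with the tertiary propargyl group at 0 °C, conditions under which aryl triisopropylsilyl ethers and the aldehyde are left alone.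

Step 3
Reactants: 4 aryl propargyl ether
Product: 7 chromene aldehyde (2,2-dimethyl-5,7-bis(triisopropylsilyloxy)-2H-chromene-8-carbaldehyde), via ortho-allenylphenol 5 (not isolated), via ortho-quinone methide 6 (not isolated)
Conditions: xylenes, 140 °C
Reagents that add atoms: none
Why: Aromatic propargyl Claisen rearrangement onto the only free ortho carbon, enolisation to 5, 1,5-hydrogen shift to 6 and oxa-6π electrocyclisation should give the 2,2-dimethylchromene fused at exactly this oxygen, the other ortho position being blocked by the formyl group, so that the placement of ring E on ring A is fixed by construction.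

Step 4
Reactants: 7 chromene aldehyde
Product: 8 chroman aldehyde (2,2-dimethyl-5,7-bis(triisopropylsilyloxy)chroman-8-carbaldehyde)
Conditions: H2 (1 atm), 10% Pd/C, EtOAc, rt
Reagents that add atoms: none
Why: Heterogeneous catalytic hydrogenation should saturate the styrene-like C3=C4 bond of the chromene to complete ring E, the hindered electron-rich aryl aldehyde and the silyl ethers being much slower to react at 1 atm.

Step 5
Reactants: 8 chroman aldehyde
Product: 9 benzylic alcohol ([2,2-dimethyl-5,7-bis(triisopropylsilyloxy)chroman-8-yl]methanol)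
Conditions: NaBH4, MeOH/THF, 0 °C
Reagents that add atoms: none
Why: Borohydride reduction of the aldehyde gives the benzylic alcohol whose carbon becomes C11a, under basic conditions that avoid ionisation of this trioxygenated benzyl system.

Step 6
Reactants: 9 benzylic alcohol; 10 2-iodo-5-methoxyphenol
Product: 11 benzyl aryl ether (8-[(2-iodo-5-methoxyphenoxy)methyl]-2,2-dimethyl-5,7-bis(triisopropylsilyloxy)chroman)
Conditions: PPh3, DIAD, THF, 0 °C to rt
Reagents that add atoms: none
Why: Mitsunobu etherification of the acidic ortho-iodophenol with the primary benzylic alcohol should form the O11–C11a bond under neutral conditions, with no stereocentre involved.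

Step 7
Reactants: 11 benzyl aryl ether; 12 ethyl diazoacetate
Product: 13 aryldiazoacetate (ethyl 2-diazo-2-[2-{[2,2-dimethyl-5,7-bis(triisopropylsilyloxy)chroman-8-yl]methoxy}-4-methoxyphenyl]acetate)
Conditions: Pd(PPh3)4 (5 mol %), Ag2CO3 (0.5 equiv), Et3N, toluene, rt
Reagents that add atoms: none
Why: Palladium-catalysed cross-coupling of the aryl iodide with the C–H bond of ethyl diazoacetate, a known way to aryldiazoacetates that keeps the diazo group at room temperature, should place the carbene precursor on the carbon that becomes C6a.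

Step 8
Reactants: 13 aryldiazoacetate
Product: 14 cis ester (ethyl (2S,3R)-2-[2,2-dimethyl-5,7-bis(triisopropylsilyloxy)chroman-8-yl]-6-methoxy-2,3-dihydro-1-benzofuran-3-carboxylate)
Conditions: Rh2(R-PTTL)4 (2 mol %), toluene, −60 °C
Reagents that add atoms: none
Why: Enantioselective intramolecular 1,5 C–H insertion of the donor/acceptor rhodium carbene into the benzylic O–CH2 bond closes ring C: the chiral carboxylate ligands select one of the two enantiotopic C–H bonds and so set C11a, and the concerted insertion, known to give 2-aryl-2,3-dihydrobenzofuran-3-carboxylates as the kinetic cis isomers, sets C6a relative to it.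

Step 9
Reactants: 14 cis ester
Product: 16 cis alcohol ([(2S,3S)-2-[2,2-dimethyl-5,7-bis(triisopropylsilyloxy)chroman-8-yl]-6-methoxy-2,3-dihydro-1-benzofuran-3-yl]methanol), via aldehyde 15 (not isolated)
Conditions: i-Bu2AlH (3 equiv), CH2Cl2, −78 to 0 °C; aqueous KNaC4H4O6 (potassium sodium tartrate)
Reagents that add atoms: none
Why: Hydride reduction of the ester with i-Bu2AlH passes through aldehyde 15 to the primary alcohol at low temperature and without alkoxide base, so the epimerisable C3 centre (C6a) should keep its cis configuration.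

Step 10
Reactants: 16 cis alcohol
Product: 17 triol (8-[(2S,3S)-3-(hydroxymethyl)-6-methoxy-2,3-dihydro-1-benzofuran-2-yl]-2,2-dimethylchroman-5,7-diol)
Conditions: Bu4NF (2.2 equiv), AcOH (2.2 equiv), THF, 0 °C
Reagents that add atoms: none
Why: Fluoride-mediated desilylation, buffered with acetic acid so that no free phenoxide can open the benzylic C11a–O11 bond through a quinone methide, should free both phenols of ring A.

Step 11
Reactants: 17 triol
Product: 18 target ((6aS,11aS)-3-hydroxy-9-methoxypterocarpan carrying a 2,2-dimethyl-3,4-dihydro-2H-pyran ring fused at C1–C2 with its oxygen on C1)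
Conditions: PPh3, DIAD, THF (0.01 M), 0 °C to rt
Reagents that add atoms: none
Why: Intramolecular Mitsunobu etherification: the PPh3/DIAD betaine is protonated by a phenol and converts the primary C6 hydroxyl into an alkoxyphosphonium ion, which the O5 phenoxide displaces at C6 (SN2) with loss of triphenylphosphine oxide. The closest known reaction type is the Mitsunobu cyclodehydration of 3-(2-hydroxyaryl)propanols to chromans. Ring B closes in the 6-exo-tet mode. No new stereocentre is formed: C6 is a methylene, so inversion there is invisible, and C6a and C11a are carried over from step 8 (6aS,11aS), the cis fusion being the only one the tether allows. The step needs O5 over O3, ring closure over intermolecular etherification, and substitution over elimination or ionisation at C11a. The cis arrangement on ring C holds C6 next to O5 while the para hydroxyl O3 cannot reach it, high dilution suppresses dimers, and the neutral medium spares the benzylic C11a–O11 bond, so the 3-OH of the target needs no protection.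

**Compound list**

1 | 2,4,6-trihydroxybenzaldehyde | O=Cc1c(O)cc(O)cc1O | starting material
2 | 2-hydroxy-4,6-bis(triisopropylsilyloxy)benzaldehyde | O=Cc1c(O)cc(O[Si](C(C)C)(C(C)C)C(C)C)cc1O[Si](C(C)C)(C(C)C)C(C)C | intermediate
3 | 3-chloro-3-methylbut-1-yne | C#CC(C)(C)Cl | starting material
4 | 2-[(2-methylbut-3-yn-2-yl)oxy]-4,6-bis(triisopropylsilyloxy)benzaldehyde | O=Cc1c(OC(C)(C)C#C)cc(O[Si](C(C)C)(C(C)C)C(C)C)cc1O[Si](C(C)C)(C(C)C)C(C)C | intermediate
5 | 2-hydroxy-3-(3-methylbuta-1,2-dien-1-yl)-4,6-bis(triisopropylsilyloxy)benzaldehyde (ortho-allenylphenol, not isolated) | O=Cc1c(O)c(C=C=C(C)C)c(O[Si](C(C)C)(C(C)C)C(C)C)cc1O[Si](C(C)C)(C(C)C)C(C)C | intermediate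
6 | 5-(3-methylbut-2-en-1-ylidene)-6-oxo-2,4-bis(triisopropylsilyloxy)cyclohexa-1,3-diene-1-carbaldehyde (ortho-quinone methide, not isolated) | O=CC1=C(O[Si](C(C)C)(C(C)C)C(C)C)C=C(O[Si](C(C)C)(C(C)C)C(C)C)C(=CC=C(C)C)C1=O | intermediate
7 | 2,2-dimethyl-5,7-bis(triisopropylsilyloxy)-2H-chromene-8-carbaldehyde | O=Cc1c(O[Si](C(C)C)(C(C)C)C(C)C)cc(O[Si](C(C)C)(C(C)C)C(C)C)c2c1OC(C)(C)C=C2 | intermediate
8 | 2,2-dimethyl-5,7-bis(triisopropylsilyloxy)chroman-8-carbaldehyde | O=Cc1c(O[Si](C(C)C)(C(C)C)C(C)C)cc(O[Si](C(C)C)(C(C)C)C(C)C)c2c1OC(C)(C)CC2 | intermediate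
9 | [2,2-dimethyl-5,7-bis(triisopropylsilyloxy)chroman-8-yl]methanol | OCc1c(O[Si](C(C)C)(C(C)C)C(C)C)cc(O[Si](C(C)C)(C(C)C)C(C)C)c2c1OC(C)(C)CC2 | intermediate
10 | 2-iodo-5-methoxyphenol | COc1ccc(I)c(O)c1 | starting material
11 | 8-[(2-iodo-5-methoxyphenoxy)methyl]-2,2-dimethyl-5,7-bis(triisopropylsilyloxy)chroman | COc1ccc(I)c(OCc2c(O[Si](C(C)C)(C(C)C)C(C)C)cc(O[Si](C(C)C)(C(C)C)C(C)C)c3c2OC(C)(C)CC3)c1 | intermediate
12 | ethyl diazoacetate | CCOC(=O)C=[N+]=[N-] | starting material
13 | ethyl 2-diazo-2-[2-{[2,2-dimethyl-5,7-bis(triisopropylsilyloxy)chroman-8-yl]methoxy}-4-methoxyphenyl]acetate | CCOC(=O)C(=[N+]=[N-])c1ccc(OC)cc1OCc1c(O[Si](C(C)C)(C(C)C)C(C)C)cc(O[Si](C(C)C)(C(C)C)C(C)C)c2c1OC(C)(C)CC2 | intermediate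
14 | ethyl (2S,3R)-2-[2,2-dimethyl-5,7-bis(triisopropylsilyloxy)chroman-8-yl]-6-methoxy-2,3-dihydro-1-benzofuran-3-carboxylate (cis) | COc1ccc2c(c1)O[C@H](c1c(O[Si](C(C)C)(C(C)C)C(C)C)cc(O[Si](C(C)C)(C(C)C)C(C)C)c3c1OC(C)(C)CC3)[C@@H]2C(=O)OCC | intermediate
15 | (2S,3R)-2-[2,2-dimethyl-5,7-bis(triisopropylsilyloxy)chroman-8-yl]-6-methoxy-2,3-dihydro-1-benzofuran-3-carbaldehyde (cis, not isolated) | COc1ccc2c(c1)O[C@H](c1c(O[Si](C(C)C)(C(C)C)C(C)C)cc(O[Si](C(C)C)(C(C)C)C(C)C)c3c1OC(C)(C)CC3)[C@@H]2C=O | intermediate
16 | [(2S,3S)-2-[2,2-dimethyl-5,7-bis(triisopropylsilyloxy)chroman-8-yl]-6-methoxy-2,3-dihydro-1-benzofuran-3-yl]methanol (cis) | COc1ccc2c(c1)O[C@H](c1c(O[Si](C(C)C)(C(C)C)C(C)C)cc(O[Si](C(C)C)(C(C)C)C(C)C)c3c1OC(C)(C)CC3)[C@@H]2CO | intermediate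
17 | 8-[(2S,3S)-3-(hydroxymethyl)-6-methoxy-2,3-dihydro-1-benzofuran-2-yl]-2,2-dimethylchroman-5,7-diol (cis) | COc1ccc2c(c1)O[C@H](c1c(O)cc(O)c3c1OC(C)(C)CC3)[C@@H]2CO | intermediate
18 | (6aS,11aS)-3-hydroxy-9-methoxypterocarpan with a 2,2-dimethyl-3,4-dihydro-2H-pyran ring fused at C1–C2 (oxygen on C1) | COc1ccc2c(c1)O[C@@H]1c3c(cc(O)c4c3OC(C)(C)CC4)OC[C@H]21 | target

**Totals and risks**

Total step count: 11. Longest linear sequence: 11 steps (from 1; compounds 3, 10 and 12 are purchased).

Three steps most likely to fail:

(a) Step 8. The very electron-rich, doubly ortho-substituted benzylic C–H bond may react by stepwise hydride transfer to the carbene, and the resulting zwitterion can close without preference at C3, so that cis/trans selectivity erodes; the ester centre may also epimerise on handling. This fallback repairs the C3 (C6a) configuration only; it does not raise the enantiomeric purity at C11a. It sets out from 14 as the mixture of C3 epimers and returns at 17. Cleavage of both silyl ethers with Bu4NF/AcOH in THF should give the diphenol ester ethyl (2S)-2-(5,7-dihydroxy-2,2-dimethylchroman-8-yl)-6-methoxy-2,3-dihydro-1-benzofuran-3-carboxylate F1. DBU (0.2 equiv) in CH2Cl2 at rt equilibrates C3 through the ester enolate, and because only the cis epimer can transesterify onto the ortho phenol O5, the mixture should drain into the cis-fused lactone (6aR,11aS)-6-oxo analogue of 18 F2. LiBH4 in THF at 0 °C then opens this aryl ester reductively to triol 17, which enters step 11 unchanged.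

(b) Step 11. The alkoxyphosphonium ion may be intercepted by the para phenol of a second molecule or by the hydrazide, or may lose the C6a proton to give the exocyclic alkene. The fallback sets out from 16 and returns at 18. With both phenols still silylated, MsCl/Et3N (CH2Cl2, 0 °C) should convert the primary alcohol into the mesylate [(2S,3S)-2-[2,2-dimethyl-5,7-bis(triisopropylsilyloxy)chroman-8-yl]-6-methoxy-2,3-dihydro-1-benzofuran-3-yl]methyl methanesulfonate F3. Bu4NF (2.2 equiv, THF, 0 °C) then removes the silyl groups, and the liberated O5 phenoxide should close ring B at once by 6-exo-tet displacement of mesylate; the O3 phenoxide is protonated on work-up, giving 18.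

(c) Step 7. Slow oxidative addition of the hindered, electron-rich aryl iodide may let palladium carbene formation from the diazoester (dimerisation, loss of the diazo group) take over. The fallback sets out from 11 and returns at 13. Negishi-type coupling of 11 with commercial BrZnCH2CO2Et (Reformatsky reagent; Pd(dba)2, XPhos, THF, 60 °C) should give the arylacetate ethyl 2-[2-{[2,2-dimethyl-5,7-bis(triisopropylsilyloxy)chroman-8-yl]methoxy}-4-methoxyphenyl]acetate F4. Regitz diazo transfer (4-acetamidobenzenesulfonyl azide, DBU, MeCN, 0 °C to rt) then converts this arylacetate into 13.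

Further compounds
F1 | step 8 | ethyl (2S)-2-(5,7-dihydroxy-2,2-dimethylchroman-8-yl)-6-methoxy-2,3-dihydro-1-benzofuran-3-carboxylate (C3 epimers) | COc1ccc2c(c1)O[C@H](c1c(O)cc(O)c3c1OC(C)(C)CC3)C2C(=O)OCC
F2 | step 8 | (6aR,11aS)-3-hydroxy-9-methoxy-6-oxopterocarpan with the ring E dimethylpyran (cis-fused lactone, 6-oxo analogue of 18) | COc1ccc2c(c1)O[C@@H]1c3c(cc(O)c4c3OC(C)(C)CC4)OC(=O)[C@H]21
F3 | step 11 | [(2S,3S)-2-[2,2-dimethyl-5,7-bis(triisopropylsilyloxy)chroman-8-yl]-6-methoxy-2,3-dihydro-1-benzofuran-3-yl]methyl methanesulfonate | COc1ccc2c(c1)O[C@H](c1c(O[Si](C(C)C)(C(C)C)C(C)C)cc(O[Si](C(C)C)(C(C)C)C(C)C)c3c1OC(C)(C)CC3)[C@@H]2COS(C)(=O)=O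
F4 | step 7 | ethyl 2-[2-{[2,2-dimethyl-5,7-bis(triisopropylsilyloxy)chroman-8-yl]methoxy}-4-methoxyphenyl]acetate | CCOC(=O)Cc1ccc(OC)cc1OCc1c(O[Si](C(C)C)(C(C)C)C(C)C)cc(O[Si](C(C)C)(C(C)C)C(C)C)c2c1OC(C)(C)CC2
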